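**Plan**
The target is the (2S)-flavanone 5,7-dihydroxy-4'-methoxy-8-prenylflavanone. After removal of two MOM groups, the retrosynthesis cuts C2–C3 and O1–C8a of ring C together, as a formal oxa-[4+2] of an aryl methyl ketone with the ring-B aldehyde.
Enabling feature: ring C is a dihydropyranone whose O1–C8a=C4a–C4=O unit is a vinylogous ester fused into ring A. C3 is the α-carbon and C8a the β-carbon of an aryl methyl ketone, so with fluorine on C8a its enol silane (C3=C4(OSi)–C4a=C8a–F) is an arene-embedded 1-alkoxy-3-silyloxydiene equivalent.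
The acetyl bond (C4–C4a) and the prenyl bond (C8 to C1 of the prenyl group) are then cut back to 5-fluororesorcinol by two fluorine-guided ortho-lithiations.
Forward: ring A is dressed first (MOM, prenyl, acetyl, enol silane), ring B enters as the aldehyde, ring C is closed last around both, and MOM removal ends the route.
Stereochemistry: the only stereocenter, C2 (S), is set by catalyst-controlled Si-face Mukaiyama addition in the key step; the ring closure forms O1–C8a and breaks no bond at C2.

Key step: step 5

Assumption: 5-fluorobenzene-1,3-diol is taken as a purchasable starting material.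

**Route**

Step 1
Reactants: 1 5-fluorobenzene-1,3-diol (5-fluororesorcinol)
Product: 2 1-fluoro-3,5-bis(methoxymethoxy)benzene
Conditions: MOMCl (2.5 equiv), iPr2NEt (3 equiv), CH2Cl2, 0 °C → rt
Reagents that add atoms: chloromethyl methyl ether (MOMCl), COCCl
Why: Standard O-alkylation of both phenols (MOM ether formation) gives acetals that survive organolithiums and fluoride, direct ortho-metalation, and can be removed at the end without touching the aryl methyl ether of ring B.

Step 2
Reactants: 2 1-fluoro-3,5-bis(methoxymethoxy)benzene; 3 1-bromo-3-methylbut-2-ene (prenyl bromide)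
Product: 6 1-fluoro-3,5-bis(methoxymethoxy)-2-(3-methylbut-2-en-1-yl)benzene, via aryllithium 4 (not isolated), via arylcopper 5 (not isolated)
Conditions: n-BuLi (1.05 equiv), THF, −78 °C, 1 h; CuBr·SMe2 (1.1 equiv), −78 → −40 °C; 3 (1.3 equiv), −78 → 0 °C
Reagents that add atoms: none
Why: Directed ortho-metalation is expected at the C–H flanked by fluorine (strongest acidifier) and one OMOM group (coordination) rather than between the two OMOM groups, since fluoro-alkoxy-flanked C–H bonds lithiate at −78 °C while bis-alkoxy-flanked ones need higher temperature; transmetalation to arylcopper suppresses LiF loss to an aryne and gives SN2-type allylic substitution to the linear prenyl arene.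

Step 3
Reactants: 6 1-fluoro-3,5-bis(methoxymethoxy)-2-(3-methylbut-2-en-1-yl)benzene; 7 N-methoxy-N-methylacetamide
Product: 10 1-[2-fluoro-4,6-bis(methoxymethoxy)-3-(3-methylbut-2-en-1-yl)phenyl]ethan-1-one, via aryllithium 8 (not isolated), via tetrahedral lithium adduct 9 (not isolated)
Conditions: n-BuLi (1.1 equiv), THF, −78 °C, 1 h; 7 (1.5 equiv), −78 °C; H2O quench
Reagents that add atoms: none
Why: A second directed ortho-metalation takes the only remaining C–H ortho to fluorine (again F/OMOM-flanked), and Weinreb ketone synthesis stops at the chelated tetrahedral adduct, so the methyl ketone is released only on work-up with fluorine now lying between acetyl and prenyl.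

Step 4
Reactants: 10 1-[2-fluoro-4,6-bis(methoxymethoxy)-3-(3-methylbut-2-en-1-yl)phenyl]ethan-1-one
Product: 12 {1-[2-fluoro-4,6-bis(methoxymethoxy)-3-(3-methylbut-2-en-1-yl)phenyl]ethenyl}oxy(trimethyl)silane, via lithium enolate 11 (not isolated)
Conditions: LiN(SiMe3)2 (1.1 equiv), THF, −78 °C; Me3SiCl (1.3 equiv), −78 → 0 °C; pentane, filtration, used crude
Reagents that add atoms: chlorotrimethylsilane, C[Si](C)(C)Cl
Why: Kinetic enolisation of a ketone with a single enolisable side followed by O-silylation (silyl enol ether formation) under non-acidic conditions leaves the MOM acetals intact and delivers the diene equivalent for the annulation.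

Step 5
Reactants: 12 {1-[2-fluoro-4,6-bis(methoxymethoxy)-3-(3-methylbut-2-en-1-yl)phenyl]ethenyl}oxy(trimethyl)silane; 13 4-methoxybenzaldehyde
Product: 15 (2S)-5,7-bis(methoxymethoxy)-2-(4-methoxyphenyl)-8-(3-methylbut-2-en-1-yl)-2,3-dihydro-4H-chromen-4-one, via silyl aldol ether 14 (not isolated)
Conditions: 13 (1.2 equiv), chiral N-triflyl thiophosphoramide of 3,3'-bis(2,4,6-triisopropylphenyl)-BINOL (5 mol%, enantiomer selected for Si-face attack), toluene, −78 °C; then [Bu4N][Ph3SiF2] (0.3 equiv), THF–DMF, −40 → 0 °C, same flask; pH 7 buffer quench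
Reagents that add atoms: none
Why: Proposed new method: the chiral Brønsted acid activates aldehyde 13 and the C3 terminus of enol silane 12 adds to its Si face with silyl transfer (Mukaiyama aldol), parking the new C2 oxygen as TMS ether 14; catalytic fluoride then frees the C2 alkoxide, which attacks C8a ortho to the ketone and expels fluoride, and that fluoride desilylates the next molecule of 14, so Me3SiF is the only stoichiometric by-product. The closest known reactions are the Mukaiyama aldol–dihydropyranone annulation of 1-methoxy-3-silyloxybutadienes with aldehydes (stepwise hetero-Diels–Alder) and the base-mediated intramolecular SNAr of 3-hydroxy-1-(2-fluoroaryl)propan-1-ones to chroman-4-ones; fusing them into one enantioselective fluoride-relay operation on an electron-rich fluoroarene is the untested part. Ring C closes by 6-endo-trig addition of the alkoxide oxygen to the C4a=C8a bond of the aryl ketone (anionic σ-adduct held as the C4 enolate) followed by elimination of fluoride. The single stereocenter C2 is set under catalyst control in the C–C bond-forming event (Si-face attack gives 3S in 14) and is carried unchanged into 2S-15 because the SNAr forms O1–C8a and breaks no bond at C2; the catalyst hand is to be fixed in a model run, the antipode being equally accessible. The step needs SNAr to outrun retro-aldol cleavage and E1cB dehydration of the alkoxide, which the substrate supports through ortho-carbonyl activation of the C–F bond, six-membered pre-organisation, the absence of any free phenol, and an alkoxide present only at catalytic concentration in aprotic medium at low temperature; regiochemistry is not in question because C8a carries the only fluorine, so only the 8-prenyl isomer can form.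

Step 6
Reactants: 15 (2S)-5,7-bis(methoxymethoxy)-2-(4-methoxyphenyl)-8-(3-methylbut-2-en-1-yl)-2,3-dihydro-4H-chromen-4-one
Product: 16 (2S)-5,7-dihydroxy-2-(4-methoxyphenyl)-8-(3-methylbut-2-en-1-yl)-2,3-dihydro-4H-chromen-4-one
Conditions: 3 M aq. HCl–MeOH (1:4), rt → 40 °C
Reagents that add atoms: none
Why: Acid-catalysed acetal exchange with methanol (MOM ether cleavage) frees both phenols while the aryl methyl ether is inert, and dilute protic acid at near-ambient temperature should neither enolise through C2, ionise the C2–O1 bond, nor cyclise the prenyl group onto the 7-hydroxyl at a competitive rate.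

**Compound list**
1 | 5-fluorobenzene-1,3-diol | Oc1cc(O)cc(F)c1 | starting material
2 | 1-fluoro-3,5-bis(methoxymethoxy)benzene | COCOc1cc(F)cc(OCOC)c1 | intermediate
3 | 1-bromo-3-methylbut-2-ene | CC(C)=CCBr | starting material
4 | [2-fluoro-4,6-bis(methoxymethoxy)phenyl]lithium | [Li]c1c(F)cc(OCOC)cc1OCOC | intermediate
5 | [2-fluoro-4,6-bis(methoxymethoxy)phenyl]copper | [Cu]c1c(F)cc(OCOC)cc1OCOC | intermediate
6 | 1-fluoro-3,5-bis(methoxymethoxy)-2-(3-methylbut-2-en-1-yl)benzene | COCOc1cc(F)c(CC=C(C)C)c(OCOC)c1 | intermediate
7 | N-methoxy-N-methylacetamide | CON(C)C(C)=O | starting material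
8 | [2-fluoro-4,6-bis(methoxymethoxy)-3-(3-methylbut-2-en-1-yl)phenyl]lithium | [Li]c1c(F)c(CC=C(C)C)c(OCOC)cc1OCOC | intermediate
9 | lithium 1-[2-fluoro-4,6-bis(methoxymethoxy)-3-(3-methylbut-2-en-1-yl)phenyl]-1-[methoxy(methyl)amino]ethan-1-olate | CON(C)C(C)(O[Li])c1c(F)c(CC=C(C)C)c(OCOC)cc1OCOC | intermediate
10 | 1-[2-fluoro-4,6-bis(methoxymethoxy)-3-(3-methylbut-2-en-1-yl)phenyl]ethan-1-one | CC(=O)c1c(F)c(CC=C(C)C)c(OCOC)cc1OCOC | intermediate
11 | lithium 1-[2-fluoro-4,6-bis(methoxymethoxy)-3-(3-methylbut-2-en-1-yl)phenyl]ethen-1-olate | [Li]OC(=C)c1c(F)c(CC=C(C)C)c(OCOC)cc1OCOC | intermediate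
12 | {1-[2-fluoro-4,6-bis(methoxymethoxy)-3-(3-methylbut-2-en-1-yl)phenyl]ethenyl}oxy(trimethyl)silane | C=C(O[Si](C)(C)C)c1c(F)c(CC=C(C)C)c(OCOC)cc1OCOC | intermediate
13 | 4-methoxybenzaldehyde | COc1ccc(C=O)cc1 | starting material
14 | (3S)-1-[2-fluoro-4,6-bis(methoxymethoxy)-3-(3-methylbut-2-en-1-yl)phenyl]-3-(4-methoxyphenyl)-3-[(trimethylsilyl)oxy]propan-1-one | COc1ccc([C@@H](O[Si](C)(C)C)CC(=O)c2c(F)c(CC=C(C)C)c(OCOC)cc2OCOC)cc1 | intermediate
15 | (2S)-5,7-bis(methoxymethoxy)-2-(4-methoxyphenyl)-8-(3-methylbut-2-en-1-yl)-2,3-dihydro-4H-chromen-4-one | COc1ccc([C@@H]2CC(=O)c3c(OCOC)cc(OCOC)c(CC=C(C)C)c3O2)cc1 | intermediate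
16 | (2S)-5,7-dihydroxy-2-(4-methoxyphenyl)-8-(3-methylbut-2-en-1-yl)-2,3-dihydro-4H-chromen-4-one | COc1ccc([C@@H]2CC(=O)c3c(O)cc(O)c(CC=C(C)C)c3O2)cc1 | target

**Totals**
Total step count: 6. Longest linear sequence: 6 steps (1 → 16).

**Steps most likely to fail**

Step 5 (the step carrying the new-method label). The freed alkoxide may undergo retro-aldol cleavage or E1cB dehydration faster than it closes onto the electron-rich fluoroarene. Reversible aldol or base-induced ring opening and reclosure of the product may erode the enantiomeric purity. Facial selectivity with the di-ortho-substituted enol silane may be poor. Fallback, using known chemistry: it sets out from ketone 10. Claisen formylation with ethyl formate and NaH (THF, 0 → 60 °C) gives sodium (Z)-3-[2-fluoro-4,6-bis(methoxymethoxy)-3-(3-methylbut-2-en-1-yl)phenyl]-3-oxoprop-1-en-1-olate F1, not isolated. Its enolate oxygen displaces the ortho fluorine in the same pot (chromone formation from an o-fluoroaryl 1,3-dicarbonyl) to give 5,7-bis(methoxymethoxy)-8-(3-methylbut-2-en-1-yl)-4H-chromen-4-one F2. Enantioselective conjugate addition of 4-methoxyphenylboronic acid then forms the C2–aryl bond and sets C2, returning to 15. Conditions for that addition: Pd(OCOCF3)2, the t-BuPyOx ligand enantiomer that gives the 2S product, NH4PF6, H2O, ClCH2CH2Cl, 60 °C.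

Step 2. Lithiation may occur between the two OMOM groups instead of next to fluorine, the ortho-fluoro aryllithium may lose LiF to an aryne, and allylic substitution may go partly SN2′ to the reverse-prenyl isomer. Fallback: it sets out from 2. Electrophilic bromination (N-bromosuccinimide, MeCN, 0 °C) goes para to one OMOM group and ortho to fluorine to give 2-bromo-1-fluoro-3,5-bis(methoxymethoxy)benzene F3. Bromine–lithium exchange (n-BuLi, THF, −78 °C) then generates aryllithium 4 with the site fixed by the halogen, and CuBr·SMe2 followed by 3, as in step 2, returns to 6.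

Step 3. Deprotonation may occur at the benzylic-allylic CH2 of the prenyl group or at the wrong ring position, and the aryllithium may enolise the amide instead of adding to it. Fallback: it sets out from 1 and puts the acetyl group in by electrophilic substitution before the prenyl group.
- Friedel–Crafts acylation (AcOH, BF3·OEt2, 90 °C, aqueous work-up) goes para to one hydroxyl and ortho to fluorine to give 1-(2-fluoro-4,6-dihydroxyphenyl)ethan-1-one F4.
- MOMCl and NaH (DMF, 0 °C) give 1-[2-fluoro-4,6-bis(methoxymethoxy)phenyl]ethan-1-one F5.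
- N-bromosuccinimide (MeCN, 0 °C) brominates the ring position between fluorine and OMOM, para to the other OMOM, to give 1-[3-bromo-2-fluoro-4,6-bis(methoxymethoxy)phenyl]ethan-1-one F6.
- Suzuki–Miyaura coupling with 3-methylbut-2-enylboronic acid pinacol ester (Pd(OAc)2, a biarylphosphine ligand selective for the linear product, K3PO4, THF–H2O, 60 °C) returns to 10.

**Further compounds**
F1 | step 5 | sodium (Z)-3-[2-fluoro-4,6-bis(methoxymethoxy)-3-(3-methylbut-2-en-1-yl)phenyl]-3-oxoprop-1-en-1-olate | [Na+].[O-]/C=C\C(=O)c1c(F)c(CC=C(C)C)c(OCOC)cc1OCOC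
F2 | step 5 | 5,7-bis(methoxymethoxy)-8-(3-methylbut-2-en-1-yl)-4H-chromen-4-one | O=c1ccoc2c(CC=C(C)C)c(OCOC)cc(OCOC)c12
F3 | step 2 | 2-bromo-1-fluoro-3,5-bis(methoxymethoxy)benzene | COCOc1cc(F)c(Br)c(OCOC)c1
F4 | step 3 | 1-(2-fluoro-4,6-dihydroxyphenyl)ethan-1-one | CC(=O)c1c(F)cc(O)cc1O
F5 | step 3 | 1-[2-fluoro-4,6-bis(methoxymethoxy)phenyl]ethan-1-one | CC(=O)c1c(F)cc(OCOC)cc1OCOC
F6 | step 3 | 1-[3-bromo-2-fluoro-4,6-bis(methoxymethoxy)phenyl]ethan-1-one | CC(=O)c1c(F)c(Br)c(OCOC)cc1OCOC
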